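**Retrosynthetic overview**

1. Luzonoid A rests on a cis-fused cyclopenta[c]pyran whose pyran ring holds the isovaleryl acetal C1, O2 and the enol ether C3=C4. This is the oxa-[4+2] retron of a 1-oxadiene O2=C3–C4=C5 and an enol ester C9=C1 joined by the tether C6–C7–C8.
2. Endgame: C11–OH from a C4 formyl group by 1,2-reduction, then removal of three silyl ethers (aryl TBS, primary TBS at O10, tertiary TES at O8); both esters are already in place.
3. Key disconnection: C4=C5 (Knoevenagel with malondialdehyde), then C5–C9 and O2–C1 in one intramolecular inverse-demand hetero-Diels–Alder. Cyclopentane and dihydropyran close in the same step, the five-membered ring through the leading C5–C9 bond.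
4. The (E)-enol isovalerate comes from a terminal alkyne by hydroboration and stereoretentive Cu-catalysed C–O coupling of the (E)-alkenyltrifluoroborate with isovaleric acid. Ru-catalysed anti-Markovnikov addition of acids to 1-alkynes is Z-selective and would lead to the C1 epimer.
5. C8 is set by chelation-controlled ethynylation of a C8 ketone next to the C7 PMB ether; C5–C8 and C10 come from 2-deoxy-D-ribose, with C5 masked as a dithiane.

Key step: step 16

Remark: iridoid numbering is used for all intermediates (C1 acetal carbon, O2, C3=C4, C5 and C9 ring-fusion carbons, C6–C8, C10 on C8, C11 on C4). Sugar carbons C1–C5 become C5, C6, C7, C8 and C10. Malondialdehyde is written as the dialdehyde although it reacts as its enol.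

**Route**

Step 1
Reactants: 1 2-deoxy-D-ribose
Product: 2 (2R,3S)-4-(1,3-dithian-2-yl)butane-1,2,3-triol
Conditions: HS(CH2)3SH, conc. HCl, 0 °C
Reagents that add atoms: propane-1,3-dithiol, SCCCS
Why: Acid-catalysed dithioacetalisation traps the open-chain aldehyde as a 1,3-dithiane, which masks the future C5 carbonyl through the organometallic and oxidative steps and leaves both carbinol centres untouched.

Step 2
Reactants: 2 (2R,3S)-4-(1,3-dithian-2-yl)butane-1,2,3-triol
Product: 3 (S)-1-[(R)-2,2-dimethyl-1,3-dioxolan-4-yl]-2-(1,3-dithian-2-yl)ethan-1-ol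
Conditions: Me2C(OMe)2, PPTS (cat.), acetone, rt
Reagents that add atoms: 2,2-dimethoxypropane, COC(C)(C)OC
Why: Isopropylidene acetal formation under equilibrating conditions selects the terminal 1,2-diol (O8/O10), because the monosubstituted dioxolane is favoured over the cis-disubstituted dioxolane and over a 1,3-dioxane with an axial methyl group, so only the C7 hydroxyl stays free.

Step 3
Reactants: 3 (S)-1-[(R)-2,2-dimethyl-1,3-dioxolan-4-yl]-2-(1,3-dithian-2-yl)ethan-1-ol
Product: 4 2-{(S)-2-[(R)-2,2-dimethyl-1,3-dioxolan-4-yl]-2-[(4-methoxybenzyl)oxy]ethyl}-1,3-dithiane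
Conditions: NaH, PMBCl, Bu4NI (cat.), DMF, 0 °C → rt
Reagents that add atoms: 4-methoxybenzyl chloride, COc1ccc(CCl)cc1
Why: Williamson etherification installs a PMB ether at O7, chosen because its oxygen chelates magnesium in step 7 and because it can later be removed oxidatively without touching silyl ethers or the enol ester.

Step 4
Reactants: 4 2-{(S)-2-[(R)-2,2-dimethyl-1,3-dioxolan-4-yl]-2-[(4-methoxybenzyl)oxy]ethyl}-1,3-dithiane
Product: 5 (2R,3S)-4-(1,3-dithian-2-yl)-3-[(4-methoxybenzyl)oxy]butane-1,2-diol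
Conditions: AcOH/H2O (4:1), 40 °C
Reagents that add atoms: none
Why: Acid hydrolysis of the acetonide frees the 1,2-diol, while the PMB ether and the dithioacetal are stable to aqueous acetic acid.

Step 5
Reactants: 5 (2R,3S)-4-(1,3-dithian-2-yl)-3-[(4-methoxybenzyl)oxy]butane-1,2-diol
Product: 6 (2R,3S)-1-[(tert-butyldimethylsilyl)oxy]-4-(1,3-dithian-2-yl)-3-[(4-methoxybenzyl)oxy]butan-2-ol
Conditions: TBSCl, imidazole, CH2Cl2, 0 °C
Reagents that add atoms: tert-butyldimethylsilyl chloride, CC(C)(C)[Si](C)(C)Cl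
Why: Silylation discriminates the primary from the secondary hydroxyl on steric grounds, and the bulky silyl ether is a poor ligand for magnesium, so it should not compete with the PMB oxygen for chelation.

Step 6
Reactants: 6 (2R,3S)-1-[(tert-butyldimethylsilyl)oxy]-4-(1,3-dithian-2-yl)-3-[(4-methoxybenzyl)oxy]butan-2-ol
Product: 7 (S)-1-[(tert-butyldimethylsilyl)oxy]-4-(1,3-dithian-2-yl)-3-[(4-methoxybenzyl)oxy]butan-2-one
Conditions: Dess–Martin periodinane, pyridine, CH2Cl2, 0 °C → rt
Reagents that add atoms: none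
Why: Dess–Martin oxidation gives the C8 ketone under buffered, non-basic conditions, so the α-alkoxy stereocentre C7 should not epimerise and the thioacetal sulfur should not be oxidised.

Step 7
Reactants: 7 (S)-1-[(tert-butyldimethylsilyl)oxy]-4-(1,3-dithian-2-yl)-3-[(4-methoxybenzyl)oxy]butan-2-one, 8 ethynylmagnesium bromide
Product: 9 (3R,4S)-3-{[(tert-butyldimethylsilyl)oxy]methyl}-5-(1,3-dithian-2-yl)-4-[(4-methoxybenzyl)oxy]pent-1-yn-3-ol
Conditions: MgBr2·OEt2, CH2Cl2, −78 °C; then HC≡CMgBr (THF), −78 → −40 °C; H2O (pH 7)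
Reagents that add atoms: none
Why: Grignard addition under Cram chelate control, in which magnesium bridges the C8 carbonyl oxygen and the C7 PMB oxygen and the acetylide attacks the chelate from the face of the C7 hydrogen, anti to the C6 methylene, which should set C8 with the R configuration required in the target.

Step 8
Reactants: 9 (3R,4S)-3-{[(tert-butyldimethylsilyl)oxy]methyl}-5-(1,3-dithian-2-yl)-4-[(4-methoxybenzyl)oxy]pent-1-yn-3-ol
Product: 10 2-{(2S,3R)-3-{[(tert-butyldimethylsilyl)oxy]methyl}-2-[(4-methoxybenzyl)oxy]-3-[(triethylsilyl)oxy]pent-4-yn-1-yl}-1,3-dithiane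
Conditions: TESOTf, 2,6-lutidine, CH2Cl2, −78 → 0 °C
Reagents that add atoms: triethylsilyl trifluoromethanesulfonate, CC[Si](CC)(CC)OS(=O)(=O)C(F)(F)F
Why: A silyl triflate with a hindered pyridine base silylates the tertiary propargylic alcohol, which must be capped because it would otherwise close a five-membered lactol onto the C5 aldehyde once that is released.

Step 9
Reactants: 10 2-{(2S,3R)-3-{[(tert-butyldimethylsilyl)oxy]methyl}-2-[(4-methoxybenzyl)oxy]-3-[(triethylsilyl)oxy]pent-4-yn-1-yl}-1,3-dithiane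
Product: 12 potassium [(1E,3R,4S)-3-{[(tert-butyldimethylsilyl)oxy]methyl}-5-(1,3-dithian-2-yl)-4-[(4-methoxybenzyl)oxy]-3-[(triethylsilyl)oxy]pent-1-en-1-yl]trifluoroborate, via (E)-alkenyl pinacol boronate 11 (not isolated)
Conditions: HBpin, Cp2Zr(H)Cl (10 mol %), Et3N (10 mol %), CH2Cl2, 40 °C; then KHF2, MeOH/H2O, 0 °C → rt
Reagents that add atoms: pinacolborane, CC1(C)OBOC1(C)C; potassium hydrogen difluoride, F.[F-].[K+]
Why: Zirconium-catalysed hydroboration adds H–B syn and anti-Markovnikov to the terminal alkyne to give the (E)-alkenylboronate, and KHF2 then exchanges pinacol for fluoride in a short contact that should spare the alkyl silyl ethers (no aryl silyl ether is present yet).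

Step 10
Reactants: 12 potassium [(1E,3R,4S)-3-{[(tert-butyldimethylsilyl)oxy]methyl}-5-(1,3-dithian-2-yl)-4-[(4-methoxybenzyl)oxy]-3-[(triethylsilyl)oxy]pent-1-en-1-yl]trifluoroborate, 13 isovaleric acid
Product: 14 (1E,3R,4S)-3-{[(tert-butyldimethylsilyl)oxy]methyl}-5-(1,3-dithian-2-yl)-4-[(4-methoxybenzyl)oxy]-3-[(triethylsilyl)oxy]pent-1-en-1-yl 3-methylbutanoate
Conditions: isovaleric acid (excess), CuBr (cat.), DMAP, 4 Å MS, O2 (1 atm), CH2Cl2, 40 °C
Reagents that add atoms: none
Why: Chan–Lam-type oxidative copper-catalysed C–O coupling of an alkenyltrifluoroborate with a carboxylic acid transfers the alkenyl group with retention, so the E geometry fixed in step 9 is carried into the enol isovalerate, whereas ruthenium-catalysed anti-Markovnikov addition of acids to 1-alkynes gives mainly Z-enol esters.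

Step 11
Reactants: 14 (1E,3R,4S)-3-{[(tert-butyldimethylsilyl)oxy]methyl}-5-(1,3-dithian-2-yl)-4-[(4-methoxybenzyl)oxy]-3-[(triethylsilyl)oxy]pent-1-en-1-yl 3-methylbutanoate
Product: 15 (1E,3R,4S)-3-{[(tert-butyldimethylsilyl)oxy]methyl}-5-(1,3-dithian-2-yl)-4-hydroxy-3-[(triethylsilyl)oxy]pent-1-en-1-yl 3-methylbutanoate
Conditions: DDQ, CH2Cl2/pH 7 buffer, 0 °C
Reagents that add atoms: none
Why: Oxidative PMB cleavage with DDQ in a buffered two-phase medium frees the C7 hydroxyl, and the enol ester, the silyl ethers and (at 0 °C) the aliphatic dithiane are expected to survive.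

Step 12
Reactants: 16 (E)-4-hydroxycinnamic acid
Product: 18 (E)-3-{4-[(tert-butyldimethylsilyl)oxy]phenyl}acrylic acid, via silyl ester silyl ether 17 (not isolated)
Conditions: TBSCl, imidazole, DMF, rt; then AcOH, THF/H2O, rt
Reagents that add atoms: tert-butyldimethylsilyl chloride, CC(C)(C)[Si](C)(C)Cl
Why: Exhaustive silylation followed by selective hydrolysis of the very labile silyl ester leaves the phenol protected, which prevents self-acylation in step 13.

Step 13
Reactants: 15 (1E,3R,4S)-3-{[(tert-butyldimethylsilyl)oxy]methyl}-5-(1,3-dithian-2-yl)-4-hydroxy-3-[(triethylsilyl)oxy]pent-1-en-1-yl 3-methylbutanoate, 18 (E)-3-{4-[(tert-butyldimethylsilyl)oxy]phenyl}acrylic acid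
Product: 20 (2S,3R,4E)-3-{[(tert-butyldimethylsilyl)oxy]methyl}-1-(1,3-dithian-2-yl)-5-[(3-methylbutanoyl)oxy]-3-[(triethylsilyl)oxy]pent-4-en-2-yl (E)-3-{4-[(tert-butyldimethylsilyl)oxy]phenyl}acrylate, via mixed anhydride 19 (not isolated)
Conditions: 18, 2,4,6-Cl3C6H2COCl, Et3N, THF, rt; then 15, DMAP, toluene, rt
Reagents that add atoms: none
Why: Yamaguchi esterification through the mixed anhydride acylates the hindered secondary C7 hydroxyl at oxygen, so the C7 configuration is retained.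

Step 14
Reactants: 20 (2S,3R,4E)-3-{[(tert-butyldimethylsilyl)oxy]methyl}-1-(1,3-dithian-2-yl)-5-[(3-methylbutanoyl)oxy]-3-[(triethylsilyl)oxy]pent-4-en-2-yl (E)-3-{4-[(tert-butyldimethylsilyl)oxy]phenyl}acrylate
Product: 21 (3S,4R,5E)-4-{[(tert-butyldimethylsilyl)oxy]methyl}-6-[(3-methylbutanoyl)oxy]-1-oxo-4-[(triethylsilyl)oxy]hex-5-en-3-yl (E)-3-{4-[(tert-butyldimethylsilyl)oxy]phenyl}acrylate
Conditions: MeI, CaCO3, MeCN/H2O (9:1), 40 °C
Reagents that add atoms: water, O
Why: S-Methylation of the dithiane and hydrolysis of the sulfonium ion release the aldehyde under nearly neutral conditions, chosen so that the β-acyloxy aldehyde does not lose the coumarate by elimination; the aldehyde is used without storage.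

Step 15
Reactants: 22 1,1,3,3-tetramethoxypropane
Product: 23 malondialdehyde (used at once as a dried CH2Cl2 solution of its enol)
Conditions: 1 M aq. HCl, rt; extraction into CH2Cl2, Na2SO4
Reagents that add atoms: water, O
Why: Acid hydrolysis of the bis-acetal liberates malondialdehyde, which is stable enough in cold dilute solution as its enol to be used directly.

Step 16
Reactants: 21 (3S,4R,5E)-4-{[(tert-butyldimethylsilyl)oxy]methyl}-6-[(3-methylbutanoyl)oxy]-1-oxo-4-[(triethylsilyl)oxy]hex-5-en-3-yl (E)-3-{4-[(tert-butyldimethylsilyl)oxy]phenyl}acrylate, 23 malondialdehyde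
Product: 25 silyl-protected 11-oxo-luzonoid A [(1S,5S,7S,8R,9S), iridoid numbering: 1-O-isovaleryl, 4-CHO, 7-O-(E)-4-(TBSO)cinnamoyl, 8-OTES, 8-CH2OTBS], via alkylidene malondialdehyde 24 (not isolated)
Conditions: EDDA (10 mol %), Na2SO4, CH2Cl2, 0 °C → rt
Reagents that add atoms: none
Why: In a domino Knoevenagel–hetero-Diels–Alder reaction, the ammonium acetate catalyst condenses the C5 aldehyde of 21 with the acidic CH2 of 23 to give the 2-alkylidene-1,3-dialdehyde 24, whose 1-oxadiene O2=C3–C4=C5 (LUMO lowered by the second formyl group) adds with inverse electron demand across the enol ester C9=C1, the nucleophilic C9 bonding to C5 and O2 to the acyloxy-bearing C1. The closest known reaction type is the intramolecular oxa-[4+2] of alkylidene 1,3-dicarbonyl compounds with tethered enol ethers and alkenes, together with intermolecular additions of vinyl esters to activated oxadienes. The cyclopentane closes through C5–C9 in a 5-exo-trig mode with respect to both C4=C5 and C9=C1 across the C6–C7–C8 tether, and the dihydropyran closes in the same asynchronous pericyclic event through O2–C1 (six-membered cycloaddition ring, 6-endo with respect to the enol ester). C5 and C9 are set cis because the three-atom tether cannot span a trans-fused transition state, C1 is set relative to C9 by suprafacial addition to the (E)-enol ester (isovaleryloxy cis to H-9), and the absolute sense of all three follows from C7 and C8 through an envelope transition state that keeps the C7 coumarate and the C10 silyloxymethyl group on the convex face and only the C8 silyloxy group on the concave face. The step needs diastereofacial selectivity, which rests on the two stereocentres next to the reacting carbons, and chemoselectivity for cycloaddition over β-elimination of the C7 carboxylate, which rests on the buffered, nearly neutral catalyst, the low temperature and fast intramolecular trapping of 24; the electron-poor cinnamate C=C does not compete as a dienophile.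

Step 17
Reactants: 25 silyl-protected 11-oxo-luzonoid A
Product: 26 silyl-protected luzonoid A [(1S,5S,7S,8R,9S): 1-O-isovaleryl, 4-CH2OH, 7-O-(E)-4-(TBSO)cinnamoyl, 8-OTES, 8-CH2OTBS]
Conditions: NaBH4, CeCl3·7H2O, MeOH/THF, −78 → −40 °C
Reagents that add atoms: none
Why: Luche reduction delivers hydride 1,2 to the vinylogous formate aldehyde only, giving the C11 allylic alcohol without touching the cinnamate, the acyloxy acetal or the enol ether at low temperature.

Step 18
Reactants: 26 silyl-protected luzonoid A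
Product: 27 luzonoid A
Conditions: HF·pyridine, pyridine, THF, 0 °C → rt
Reagents that add atoms: none
Why: Fluoride-mediated desilylation with pyridine-buffered HF removes the aryl TBS, primary TBS and tertiary TES ethers under weakly acidic, non-basic conditions, chosen to avoid base-induced acyl migration from O7 to the neighbouring hydroxyls and cleavage of the C1 acyloxy acetal.

**Compound list**

1 | 2-deoxy-D-ribose | O=CC[C@H](O)[C@H](O)CO | starting material
2 | (2R,3S)-4-(1,3-dithian-2-yl)butane-1,2,3-triol | S1CCCSC1C[C@H](O)[C@H](O)CO | intermediate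
3 | (S)-1-[(R)-2,2-dimethyl-1,3-dioxolan-4-yl]-2-(1,3-dithian-2-yl)ethan-1-ol | S1CCCSC1C[C@H](O)[C@H]2COC(C)(C)O2 | intermediate
4 | 2-{(S)-2-[(R)-2,2-dimethyl-1,3-dioxolan-4-yl]-2-[(4-methoxybenzyl)oxy]ethyl}-1,3-dithiane | S1CCCSC1C[C@H](OCc2ccc(OC)cc2)[C@H]3COC(C)(C)O3 | intermediate
5 | (2R,3S)-4-(1,3-dithian-2-yl)-3-[(4-methoxybenzyl)oxy]butane-1,2-diol | S1CCCSC1C[C@H](OCc2ccc(OC)cc2)[C@H](O)CO | intermediate
6 | (2R,3S)-1-[(tert-butyldimethylsilyl)oxy]-4-(1,3-dithian-2-yl)-3-[(4-methoxybenzyl)oxy]butan-2-ol | S1CCCSC1C[C@H](OCc2ccc(OC)cc2)[C@H](O)CO[Si](C)(C)C(C)(C)C | intermediate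
7 | (S)-1-[(tert-butyldimethylsilyl)oxy]-4-(1,3-dithian-2-yl)-3-[(4-methoxybenzyl)oxy]butan-2-one | S1CCCSC1C[C@H](OCc2ccc(OC)cc2)C(=O)CO[Si](C)(C)C(C)(C)C | intermediate
8 | ethynylmagnesium bromide | C#C[Mg]Br | starting material
9 | (3R,4S)-3-{[(tert-butyldimethylsilyl)oxy]methyl}-5-(1,3-dithian-2-yl)-4-[(4-methoxybenzyl)oxy]pent-1-yn-3-ol | S1CCCSC1C[C@H](OCc2ccc(OC)cc2)[C@](O)(CO[Si](C)(C)C(C)(C)C)C#C | intermediate
10 | 2-{(2S,3R)-3-{[(tert-butyldimethylsilyl)oxy]methyl}-2-[(4-methoxybenzyl)oxy]-3-[(triethylsilyl)oxy]pent-4-yn-1-yl}-1,3-dithiane | S1CCCSC1C[C@H](OCc2ccc(OC)cc2)[C@](O[Si](CC)(CC)CC)(CO[Si](C)(C)C(C)(C)C)C#C | intermediate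
11 | (E)-alkenyl pinacol boronate from 10 [(1E,3R,4S)-pent-1-en-1-yl-Bpin, other groups as in 10] | S1CCCSC1C[C@H](OCc2ccc(OC)cc2)[C@](O[Si](CC)(CC)CC)(CO[Si](C)(C)C(C)(C)C)/C=C/B3OC(C)(C)C(C)(C)O3 | intermediate
12 | potassium [(1E,3R,4S)-3-{[(tert-butyldimethylsilyl)oxy]methyl}-5-(1,3-dithian-2-yl)-4-[(4-methoxybenzyl)oxy]-3-[(triethylsilyl)oxy]pent-1-en-1-yl]trifluoroborate | S1CCCSC1C[C@H](OCc2ccc(OC)cc2)[C@](O[Si](CC)(CC)CC)(CO[Si](C)(C)C(C)(C)C)/C=C/[B-](F)(F)F.[K+] | intermediate
13 | isovaleric acid (3-methylbutanoic acid) | CC(C)CC(O)=O | starting material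
14 | (1E,3R,4S)-3-{[(tert-butyldimethylsilyl)oxy]methyl}-5-(1,3-dithian-2-yl)-4-[(4-methoxybenzyl)oxy]-3-[(triethylsilyl)oxy]pent-1-en-1-yl 3-methylbutanoate | S1CCCSC1C[C@H](OCc2ccc(OC)cc2)[C@](O[Si](CC)(CC)CC)(CO[Si](C)(C)C(C)(C)C)/C=C/OC(=O)CC(C)C | intermediate
15 | (1E,3R,4S)-3-{[(tert-butyldimethylsilyl)oxy]methyl}-5-(1,3-dithian-2-yl)-4-hydroxy-3-[(triethylsilyl)oxy]pent-1-en-1-yl 3-methylbutanoate | S1CCCSC1C[C@H](O)[C@](O[Si](CC)(CC)CC)(CO[Si](C)(C)C(C)(C)C)/C=C/OC(=O)CC(C)C | intermediate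
16 | (E)-4-hydroxycinnamic acid | OC(=O)/C=C/c1ccc(O)cc1 | starting material
17 | tert-butyldimethylsilyl (E)-3-{4-[(tert-butyldimethylsilyl)oxy]phenyl}acrylate | CC(C)(C)[Si](C)(C)OC(=O)/C=C/c1ccc(O[Si](C)(C)C(C)(C)C)cc1 | intermediate
18 | (E)-3-{4-[(tert-butyldimethylsilyl)oxy]phenyl}acrylic acid | OC(=O)/C=C/c1ccc(O[Si](C)(C)C(C)(C)C)cc1 | intermediate
19 | (E)-3-{4-[(tert-butyldimethylsilyl)oxy]phenyl}acrylic 2,4,6-trichlorobenzoic anhydride | CC(C)(C)[Si](C)(C)Oc1ccc(/C=C/C(=O)OC(=O)c2c(Cl)cc(Cl)cc2Cl)cc1 | intermediate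
20 | (2S,3R,4E)-3-{[(tert-butyldimethylsilyl)oxy]methyl}-1-(1,3-dithian-2-yl)-5-[(3-methylbutanoyl)oxy]-3-[(triethylsilyl)oxy]pent-4-en-2-yl (E)-3-{4-[(tert-butyldimethylsilyl)oxy]phenyl}acrylate | S1CCCSC1C[C@H](OC(=O)/C=C/c2ccc(O[Si](C)(C)C(C)(C)C)cc2)[C@](O[Si](CC)(CC)CC)(CO[Si](C)(C)C(C)(C)C)/C=C/OC(=O)CC(C)C | intermediate
21 | (3S,4R,5E)-4-{[(tert-butyldimethylsilyl)oxy]methyl}-6-[(3-methylbutanoyl)oxy]-1-oxo-4-[(triethylsilyl)oxy]hex-5-en-3-yl (E)-3-{4-[(tert-butyldimethylsilyl)oxy]phenyl}acrylate | O=CC[C@H](OC(=O)/C=C/c1ccc(O[Si](C)(C)C(C)(C)C)cc1)[C@](O[Si](CC)(CC)CC)(CO[Si](C)(C)C(C)(C)C)/C=C/OC(=O)CC(C)C | intermediate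
22 | 1,1,3,3-tetramethoxypropane | COC(OC)CC(OC)OC | starting material
23 | malondialdehyde | O=CCC=O | intermediate
24 | 2-alkylidenemalondialdehyde from 21 [C5=C4(CHO)2, other groups as in 21] | O=CC(C=O)=CC[C@H](OC(=O)/C=C/c1ccc(O[Si](C)(C)C(C)(C)C)cc1)[C@](O[Si](CC)(CC)CC)(CO[Si](C)(C)C(C)(C)C)/C=C/OC(=O)CC(C)C | intermediate
25 | silyl-protected 11-oxo-luzonoid A, (1S,4aS,6S,7R,7aS)-7-{[(tert-butyldimethylsilyl)oxy]methyl}-6-{[(E)-3-{4-[(tert-butyldimethylsilyl)oxy]phenyl}acryloyl]oxy}-4-formyl-7-[(triethylsilyl)oxy]-1,4a,5,6,7,7a-hexahydrocyclopenta[c]pyran-1-yl 3-methylbutanoate | CC(C)CC(=O)O[C@@H]1OC=C(C=O)[C@H]2C[C@H](OC(=O)/C=C/c3ccc(O[Si](C)(C)C(C)(C)C)cc3)[C@](O[Si](CC)(CC)CC)(CO[Si](C)(C)C(C)(C)C)[C@@H]12 | intermediate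
26 | silyl-protected luzonoid A (as 25 with 4-hydroxymethyl in place of 4-formyl) | CC(C)CC(=O)O[C@@H]1OC=C(CO)[C@H]2C[C@H](OC(=O)/C=C/c3ccc(O[Si](C)(C)C(C)(C)C)cc3)[C@](O[Si](CC)(CC)CC)(CO[Si](C)(C)C(C)(C)C)[C@@H]12 | intermediate
27 | luzonoid A | CC(C)CC(=O)O[C@@H]1OC=C(CO)[C@H]2C[C@H](OC(=O)/C=C/c3ccc(O)cc3)[C@](O)(CO)[C@@H]12 | target

**Step count and risks**

Total step count: 18 (including the two side steps 12 and 15).
Longest linear sequence: 16 steps (steps 1–11, 13, 14, 16, 17, 18).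

Steps most likely to fail:

1. Step 16. The C7 coumarate may be lost by β-elimination, through the enamine of aldehyde 21 or by γ-deprotonation of the alkylidene dialdehyde 24, faster than condensation and cycloaddition; facial selectivity may also be low. The fallback carries O7 through ring formation as the PMB ether, a much poorer leaving group, and acylates afterwards. It sets out from 14: MeI/CaCO3 in aqueous MeCN should release the β-(4-methoxybenzyloxy) aldehyde F1. Condensation with 23 under the same EDDA conditions should give the alkylidene malondialdehyde F2 (not isolated) and, by the same oxa-[4+2], the 7-O-PMB cycloadduct F3. Buffered DDQ should free the C7 alcohol F4, since the vinylogous formate enol ether is too electron-poor to be oxidised. Yamaguchi esterification with 18 (through 19) then comes back to the route at 25.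

2. Step 10. The dithiane sulfur may bind copper so that turnover stalls and protodeboronation or oxidative homocoupling of the alkenylborate takes over. The fallback removes sulfur before the coupling and changes the aldehyde mask. It sets out from 10: PhI(OCOCF3)2 in MeOH at 0 °C should transacetalise the dithiane to the dimethyl acetal alkyne F5. Hydroboration as in step 9 should give the pinacol boronate F6 (not isolated) and, with KHF2, the trifluoroborate F7. Copper-catalysed coupling with 13 should give the enol isovalerate F8, DDQ the C7 alcohol F9, and Yamaguchi esterification with 18 (through 19) the coumarate dimethyl acetal F10. Chemoselective acetal cleavage with TESOTf/2,4,6-collidine in CH2Cl2 at 0 °C followed by water comes back to the route at 21.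

3. Step 18. The acid-labile array of C1 acyloxy acetal, enol ether and C11 allylic alcohol may ionise during the long HF exposure that the tertiary TES ether needs. The fallback reverses the order of the endgame. It sets out from 25, whose enol ether is deactivated as a vinylogous formate: HF·pyridine/pyridine should give the desilylated aldehyde 11-oxo-luzonoid A F11, and Luche reduction at −78 °C as the last operation comes back to the route at 27.

**Further compounds**

F1 | step 16 | (1E,3R,4S)-3-{[(tert-butyldimethylsilyl)oxy]methyl}-4-[(4-methoxybenzyl)oxy]-6-oxo-3-[(triethylsilyl)oxy]hex-1-en-1-yl 3-methylbutanoate | O=CC[C@H](OCc1ccc(OC)cc1)[C@](O[Si](CC)(CC)CC)(CO[Si](C)(C)C(C)(C)C)/C=C/OC(=O)CC(C)C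
F2 | step 16 | 2-alkylidenemalondialdehyde from F1 [C5=C4(CHO)2, other groups as in F1] | O=CC(C=O)=CC[C@H](OCc1ccc(OC)cc1)[C@](O[Si](CC)(CC)CC)(CO[Si](C)(C)C(C)(C)C)/C=C/OC(=O)CC(C)C
F3 | step 16 | 7-O-PMB cycloadduct, (1S,4aS,6S,7R,7aS)-7-{[(tert-butyldimethylsilyl)oxy]methyl}-4-formyl-6-[(4-methoxybenzyl)oxy]-7-[(triethylsilyl)oxy]-1,4a,5,6,7,7a-hexahydrocyclopenta[c]pyran-1-yl 3-methylbutanoate | CC(C)CC(=O)O[C@@H]1OC=C(C=O)[C@H]2C[C@H](OCc3ccc(OC)cc3)[C@](O[Si](CC)(CC)CC)(CO[Si](C)(C)C(C)(C)C)[C@@H]12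
F4 | step 16 | 7-hydroxy cycloadduct (as F3 with free 6-OH in the systematic numbering) | CC(C)CC(=O)O[C@@H]1OC=C(C=O)[C@H]2C[C@H](O)[C@](O[Si](CC)(CC)CC)(CO[Si](C)(C)C(C)(C)C)[C@@H]12
F5 | step 10 | (3R,4S)-3-{[(tert-butyldimethylsilyl)oxy]methyl}-6,6-dimethoxy-4-[(4-methoxybenzyl)oxy]-3-[(triethylsilyl)oxy]hex-1-yne | COC(OC)C[C@H](OCc1ccc(OC)cc1)[C@](O[Si](CC)(CC)CC)(CO[Si](C)(C)C(C)(C)C)C#C
F6 | step 10 | (E)-alkenyl pinacol boronate from F5 | COC(OC)C[C@H](OCc1ccc(OC)cc1)[C@](O[Si](CC)(CC)CC)(CO[Si](C)(C)C(C)(C)C)/C=C/B2OC(C)(C)C(C)(C)O2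
F7 | step 10 | potassium (E)-alkenyltrifluoroborate from F5 | COC(OC)C[C@H](OCc1ccc(OC)cc1)[C@](O[Si](CC)(CC)CC)(CO[Si](C)(C)C(C)(C)C)/C=C/[B-](F)(F)F.[K+]
F8 | step 10 | (1E,3R,4S)-3-{[(tert-butyldimethylsilyl)oxy]methyl}-6,6-dimethoxy-4-[(4-methoxybenzyl)oxy]-3-[(triethylsilyl)oxy]hex-1-en-1-yl 3-methylbutanoate | COC(OC)C[C@H](OCc1ccc(OC)cc1)[C@](O[Si](CC)(CC)CC)(CO[Si](C)(C)C(C)(C)C)/C=C/OC(=O)CC(C)C
F9 | step 10 | (1E,3R,4S)-3-{[(tert-butyldimethylsilyl)oxy]methyl}-4-hydroxy-6,6-dimethoxy-3-[(triethylsilyl)oxy]hex-1-en-1-yl 3-methylbutanoate | COC(OC)C[C@H](O)[C@](O[Si](CC)(CC)CC)(CO[Si](C)(C)C(C)(C)C)/C=C/OC(=O)CC(C)C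
F10 | step 10 | (3S,4R,5E)-4-{[(tert-butyldimethylsilyl)oxy]methyl}-1,1-dimethoxy-6-[(3-methylbutanoyl)oxy]-4-[(triethylsilyl)oxy]hex-5-en-3-yl (E)-3-{4-[(tert-butyldimethylsilyl)oxy]phenyl}acrylate | COC(OC)C[C@H](OC(=O)/C=C/c1ccc(O[Si](C)(C)C(C)(C)C)cc1)[C@](O[Si](CC)(CC)CC)(CO[Si](C)(C)C(C)(C)C)/C=C/OC(=O)CC(C)C
F11 | step 18 | 11-oxo-luzonoid A | CC(C)CC(=O)O[C@@H]1OC=C(C=O)[C@H]2C[C@H](OC(=O)/C=C/c3ccc(O)cc3)[C@](O)(CO)[C@@H]12
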